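(The data were computed for an exercise; noise was put on by code.)

Two questions came with the hunch that Sunday's flask is Wednesday's over again, and that Wednesday's and Saturday's are one curve on two clocks. The readings can test that.

common to all: Sbt 1.00 M
- Wednesday's: Ctl 0.00200 M
- Saturday's: Ctl 0.00600 M
- Sunday's: Ctl 0.00200 M; time 26 min

| run | time / min | [Pdt] / M |
|---|---|---|
| Wednesday's run | 0.93 | 0.051 |
| Wednesday's run | 1.9 | 0.106 |
| Wednesday's run | 2.8 | 0.167 |
| Wednesday's run | 3.7 | 0.216 |
| Wednesday's run | 4.6 | 0.281 |
| Wednesday's run | 5.6 | 0.320 |
| Wednesday's run | 6.5 | 0.364 |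
| Saturday's run | 0.93 | 0.184 |
| Saturday's run | 1.9 | 0.363 |
| Saturday's run | 2.8 | 0.510 |
| Saturday's run | 3.7 | 0.609 |
| Saturday's run | 4.6 | 0.706 |
| Saturday's run | 5.6 | 0.785 |
| Saturday's run | 6.5 | 0.848 |

(each reading ± 0.008 M)

1. order of the initial rate in [Ctl], near the charge of the Wednesday's run, the rate being that where two percent of its Sbt are Pdt
2. Pdt in the Sunday's run at 26 min, as a share of the Sbt charged

- Overall: Sbt -> Pdt, with Ctl as catalyst.
- Constant volume, constant temperature.
- Bound and free are read together.
- An order is taken over about fifteen percent of the charge, up and down.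

Sunday's flask has Wednesday's charge of Ctl, 0.00200 M. Wednesday's flask reaches c(Pdt) = 0.364 M at 6.5 min, and Saturday's flask reaches 0.363 M at 1.9 min. The quotient of those times, a reading of 3.42, is the clock ratio, the time one flask needs for a given c(Pdt) over the time another needs for the same c(Pdt) (time normalisation, in the usual term).

Ctl differs by a factor of 3.00 between these flasks, so the ratio gives a mean order of 1.12. That order spans the whole step in charge and comes from well into the runs, so it is a loose answer to the first question.

For Sunday's flask, the end is taken as the full charge, 1.00 M, since Saturday's flask is still climbing at its last reading, 0.848 M. On Saturday's clock, Sunday's 26 min becomes 7.60 min, past that flask's last reading at 6.5 min. The remainder of Saturday's charge falls from 0.294 M at 4.6 min to 0.152 M at 6.5 min, a first-order pace of 0.347 min⁻¹. Continued to 7.60 min, that pace gives 89.6%.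

The forecast stands higher on the order and slightly lower on the yield, at 1.2 and 89%, with the caution “Slow catalyst death beyond 6.5 min is untested”.

The flask gives an order of 1.5 and 94.9% at 26 min, which is 5.3 percentage points above this reckoning.

    Ctl + Sbt ⇌ Ctl.Sbt, settled at all times (17.40 L mol⁻¹)
    Ctl.Sbt → Pdt + Ctl (61.20 min⁻¹)
    2 Ctl ⇌ Ctl2, settled at all times (18700 L mol⁻¹)
    Ctl + G → J

Where two percent of Wednesday's Sbt have turned, Saturday's flask makes Pdt at 0.21 M min⁻¹ and Wednesday's flask at 0.061 M min⁻¹. Saturday's flask stands at half its charge as Pdt at 2.81 min. The clock ratio carries that to 9.62 min for Wednesday's flask, which stands there at 9.03 min.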